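Millimolar was the unit I reckoned in for this flask, and the sum I wanted was how many millimolar of coupling partner a run had been charged for each millimolar of starting material it had lost by the time it stopped. I laid the earlier runs on a ladder of times. On the fastest rung, before the first reading, the north run had already changed: starting material read 47% at 10.0 s. Single product read low from the first reading on, its highest reading being 3% in north-west at 80.0 s, and I drew no conclusion from that about how it had gone. On the next rung, up to 90.0 s, north read 48%, a shift within the scatter of 2 percentage points. The top rung, 2.5 min, lay 1.18 powers of ten beyond the first reading, so I asked where this flask stops, not how fast it gets there.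

| flask | starting material | coupling partner | remark | time |
|---|---|---|---|---|
| north | 0.010 M | 13 mM | run made earlier |  |
| south | 0.010 M | 20 mM | run made earlier |  |
| north-west | 0.020 M | 9 mM | run made earlier |  |
| flask | 0.010 M | 9.00 mM |  | 2.5 min |

| run | time / s | starting material / % | single product / % |
|---|---|---|---|
| north | 10.0 | 47 | 0 |
| north | 25.0 | 50 | 1 |
| north | 40.0 | 44 | 0 |
| north | 60.0 | 44 | 0 |
| north | 90.0 | 48 | 0 |
| south | 20.0 | 24 | 1 |
| south | 40.0 | 23 | 2 |
| south | 50.0 | 24 | 1 |
| south | 80.0 | 23 | 0 |
| south | 90.0 | 22 | 0 |
| north-west | 20.0 | 80 | 0 |
| north-west | 40.0 | 82 | 0 |
| north-west | 50.0 | 77 | 1 |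
| north-west | 80.0 | 78 | 3 |
| north-west | 90.0 | 75 | 0 |

(standard deviation of a reading: 2 percentage points)

- starting material at 2.5 min, in percent of the starting material charged
- single product at 2.5 min, in percent of the starting material charged
- other mono adduct at 2.5 min, in percent of the starting material charged
- bis adduct at 2.5 min, in percent of the starting material charged

North's mean reading of 46.6% meant 5.34 mM lost against 13 mM charged, and that ratio, 2.43, is the partner cost. South gave 2.60 and north-west 2.08, so it is no constant, but north shares this flask's starting charge. Dividing 9.00 mM by north's cost, I expected 63.0% of the starting material left in this flask.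

The forecast, reasoning that “the first addition is fast and the second is faster still”, gave 63% starting material, 0.5% single product, 0.5% other mono adduct and 36% bis adduct.

The flask gave 62.3% starting material, 0% single product, 4.59% other mono adduct and 33.1% bis adduct, from this scheme:

    coupling partner → decomposition product (k = 8.49 × 10⁻⁵ s⁻¹)
    coupling partner + single product → bis adduct + released group (k = 170 M⁻¹ s⁻¹)
    coupling partner → decomposed reagent (k = 0.111 s⁻¹)
    starting material + coupling partner → other mono adduct + released group (k = 5.41 M⁻¹ s⁻¹)
    starting material + coupling partner ⇌ single product + released group (K = 0.911, k = 95.5 M⁻¹ s⁻¹)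
    coupling partner + other mono adduct → bis adduct + released group (k = 34.1 M⁻¹ s⁻¹)

In the flask, coupling partner, the limiting reagent, stood at 2.07% of its charge after 0.250 min and 0% after 2.50 min. The flask's own partner cost came to 2.39, against north's 2.43. For the neighbour flask charged with 0.015 M of coupling partner, north's cost puts the starting material left at 38.4%, and that neighbour held 39.1%.

The runs are calculated from invented constants, and the scatter is random.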